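The route rests on one disconnection: the cyclopentane of the spiro[4.5]decane, whose CH(OH) sits next to a ring CH carrying C(CH2OAc)=CH–diene (a homoallylic alcohol), is opened between these two carbons to an aldehyde on the spiro carbon and a trisubstituted alkene three carbons down the chain. In the forward sense a Lewis-acid carbonyl-ene reaction closes the five-membered ring, sets both new stereocentres and moves the alkene into conjugation with the diene in a single operation. The precursor is a fully substituted cyclohexane built from (S)-carvone with a neopentyl aldehyde, a silylated tertiary alcohol, the tetrasubstituted enal and a (Z)-configured skipped-triene arm carrying the acetate.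

Key step: step 23

Remark (locants): the cyclohexane keeps the carvone numbering throughout: C1 is the former carbonyl carbon (later the spiro carbon), C2 carries the methyl group, C5 the three-carbon unit and C6 the silyloxypropyl chain; the "upper face" is the face of the C6 chain; the arm carbons are Cα to Cε counted from C1.

Assumption: compounds 2, 23, 25 and 28 are bought; 25 can otherwise be made in one step from propargyl alcohol and Bu3SnH.

Step 1
Reactants: 1 (S)-carvone; 2 tert-butyl(3-iodopropoxy)dimethylsilane
Product: 3 trans-6-(3-silyloxypropyl)carvone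
Conditions: LiN(iPr)2, THF, −78 °C; then 2, DMPU, −78 → −20 °C
Reagents that add atoms: none
Why: Kinetic deprotonation gives the cross-conjugated lithium enolate at C6, and its SN2 alkylation should take the iodide in anti to the neighbouring isopropenyl group, which sets C6 trans to C5.

Step 2
Reactants: 3 trans-6-(3-silyloxypropyl)carvone
Product: 4 epoxy ketone
Conditions: 30% H2O2, NaOH (cat.), MeOH, 0 °C
Reagents that add atoms: hydrogen peroxide, OO
Why: Weitz–Scheffer nucleophilic epoxidation of the enone, in which hydroperoxide should add to C3 on the face away from the C5 isopropenyl group as it does with carvone itself, so that the oxirane oxygen (the future C2 hydroxyl) lies on the upper face.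

Step 3
Reactants: 5 allyl alcohol
Product: 7 (allyloxymethyl)triphenylphosphonium chloride, via allyl chloromethyl ether 6 (not isolated)
Conditions: (CH2O)n, HCl (g), CaCl2, 0 °C; then PPh3, toluene, 50 °C
Reagents that add atoms: paraformaldehyde (formaldehyde unit), C=O; hydrogen chloride, Cl; triphenylphosphine, c1ccc(cc1)P(c1ccccc1)c1ccccc1
Why: Chloromethylation of the alcohol gives the α-chloro ether, which quaternises triphenylphosphine by SN2 displacement to the Wittig salt.

Step 4
Reactants: 4 epoxy ketone; 7 (allyloxymethyl)triphenylphosphonium chloride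
Product: 8 allyl enol ether
Conditions: 7, KN(SiMe3)2, THF, 0 °C; then 4, 0 °C → rt
Reagents that add atoms: none
Why: Wittig olefination with the alkoxymethylene ylide turns the ketone into an allyl enol ether; the oxirane should survive the non-nucleophilic base, and the enol ether geometry is of no consequence.

Step 5
Reactants: 8 allyl enol ether
Product: 9 epoxy aldehyde with quaternary C1
Conditions: toluene, 130 °C, sealed tube
Reagents that add atoms: none
Why: Claisen rearrangement ([3,3]) of the allyl vinyl ether forms the C1–Cα bond and the aldehyde together, and the allyl group should arrive on the lower face of C1, away from the oxirane oxygen and the C6 chain, which sets the quaternary centre with the formyl group on the upper face.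

Step 6
Reactants: 9 epoxy aldehyde with quaternary C1
Product: 10 diol
Conditions: LiEt3BH, THF, 0 °C → rt; then H2O
Reagents that add atoms: none
Why: Hydride reduces the aldehyde and opens the trisubstituted epoxide by SN2 attack at the less substituted C3, so the C2–O bond keeps its configuration and the tertiary alcohol ends up cis to the hydroxymethyl group.

Step 7
Reactants: 10 diol
Product: 11 triol
Conditions: disiamylborane (from BH3·THF and 2-methylbut-2-ene), THF, 0 °C; then NaOH, H2O2
Reagents that add atoms: hydrogen peroxide, OO
Why: Hydroboration–oxidation with the hindered dialkylborane is anti-Markovnikov and should select the monosubstituted allyl alkene over the 1,1-disubstituted isopropenyl group.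

Step 8
Reactants: 11 triol
Product: 13 acetate pivalate, via monopivalate 12 (not isolated)
Conditions: pivaloyl chloride (1.1 equiv), pyridine, CH2Cl2, −20 °C; then Ac2O, DMAP, rt
Reagents that add atoms: pivaloyl chloride, CC(C)(C)C(Cl)=O; acetic anhydride, CC(=O)OC(C)=O
Why: Acylation by steric demand: the bulky acyl chloride should take only the unhindered primary hydroxyl at Cγ, the neopentyl hydroxyl is then acetylated under DMAP catalysis (which protects it from oxidation in step 9), and the tertiary hydroxyl stays free.

Step 9
Reactants: 13 acetate pivalate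
Product: 16 C5 ketone, via methoxy hydroperoxide 14 (not isolated), via TEMPO alkoxyamine 15 (not isolated)
Conditions: O3, MeOH/CH2Cl2, −78 °C; then FeSO4·7H2O, TEMPO, −78 °C → rt; then magnesium bis(monoperoxyphthalate) hexahydrate, rt
Reagents that add atoms: TEMPO (2,2,6,6-tetramethylpiperidin-1-oxyl, source of the carbonyl oxygen), CC1(C)CCCC(C)(C)N1[O]
Why: Oxodealkenylation: ozonolysis in methanol gives the α-methoxy hydroperoxide, reduction by divalent iron and β-scission (loss of methyl acetate) leave a C5 radical that TEMPO traps, and peracid oxidation of the alkoxyamine gives the ketone; the isopropenyl group is the only alkene present and the C5 stereocentre is no longer needed.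

Step 10
Reactants: 16 C5 ketone
Product: 17 tertiary allylic alcohol
Conditions: isopropenylmagnesium bromide, CeCl3, THF, −78 °C
Reagents that add atoms: isopropenylmagnesium bromide, CC(=C)[Mg]Br
Why: Organocerium 1,2-addition (Imamoto conditions) to the hindered, enolisable ketone should proceed without epimerising C6 or touching the esters at low temperature; the configuration of the new carbinol centre does not matter because C5 becomes sp2 in step 11.

Step 11
Reactants: 17 tertiary allylic alcohol
Product: 19 (E)-allylic alcohol triol, via allylic trimethylsilyl ether 18 (not isolated)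
Conditions: Ph3SiOReO3 (5 mol %), N,O-bis(trimethylsilyl)acetamide, Et2O, −50 → 0 °C; then K2CO3, MeOH, rt
Reagents that add atoms: none
Why: Perrhenate-catalysed 1,3-transposition of the tertiary allylic alcohol ([3,3] shift of the perrhenate ester through a chair transition state), pulled forward by silylation of the primary alcohol; the more substituted ring carbon C6 should take the pseudo-equatorial place, which puts the methyl group cis to C6 and CH2O cis to C4 ((E)-alkene), and methanolysis then removes the trimethylsilyl ether and the acetate.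

Step 12
Reactants: 19 (E)-allylic alcohol triol
Product: 20 tris(triethylsilyl) ether
Conditions: Et3SiOTf, 2,6-lutidine, CH2Cl2, −78 → 0 °C
Reagents that add atoms: triethylsilyl trifluoromethanesulfonate, CC[Si](CC)(CC)OS(=O)(=O)C(F)(F)F
Why: Silyl ether formation with a silyl triflate and a hindered base should cover both primary hydroxyls and the tertiary one.

Step 13
Reactants: 20 tris(triethylsilyl) ether
Product: 21 Cγ alcohol
Conditions: iBu2AlH, CH2Cl2, −78 °C
Reagents that add atoms: none
Why: Reductive cleavage of the pivalate by the aluminium hydride at low temperature; the silyl ethers and the tetrasubstituted alkene are inert.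

Step 14
Reactants: 21 Cγ alcohol
Product: 22 Cγ aldehyde
Conditions: Dess–Martin periodinane, pyridine, CH2Cl2, rt
Reagents that add atoms: none
Why: Dess–Martin oxidation of the only free alcohol to the aldehyde under buffered conditions that should spare the silyl ethers.

Step 15
Reactants: 23 6-methylhept-5-en-2-one
Product: 24 6-methylhepta-1,5-dien-2-yl triflate
Conditions: LiN(iPr)2, THF, −78 °C; then PhNTf2, −78 → 0 °C
Reagents that add atoms: N-phenylbis(trifluoromethanesulfonimide), O=S(=O)(N(c1ccccc1)S(=O)(=O)C(F)(F)F)C(F)(F)F
Why: Kinetic deprotonation of the methyl ketone at the methyl group and O-sulfonylation of the enolate give the 2-substituted alkenyl triflate.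

Step 16
Reactants: 24 6-methylhepta-1,5-dien-2-yl triflate; 25 (E)-3-(tributylstannyl)prop-2-en-1-ol
Product: 26 (2E)-8-methyl-4-methylidenenona-2,7-dien-1-ol
Conditions: 25, Pd(PPh3)4 (5 mol %), LiCl, THF, 60 °C
Reagents that add atoms: none
Why: Stille coupling of the alkenyl triflate with the (E)-alkenylstannane proceeds with retention at both sp2 carbons and builds the 2-substituted (E)-diene.

Step 17
Reactants: 26 (2E)-8-methyl-4-methylidenenona-2,7-dien-1-ol
Product: 27 (2E)-1-bromo-8-methyl-4-methylidenenona-2,7-diene
Conditions: CBr4, PPh3, CH2Cl2, 0 °C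
Reagents that add atoms: carbon tetrabromide, BrC(Br)(Br)Br
Why: Appel bromination of the primary allylic alcohol by SN2 displacement of the oxyphosphonium leaving group.

Step 18
Reactants: 28 methyl bis(2,2,2-trifluoroethyl)phosphonoacetate; 27 (2E)-1-bromo-8-methyl-4-methylidenenona-2,7-diene
Product: 29 α-dienylmethyl phosphonate
Conditions: 28, NaH, THF, 0 °C; then 27, 0 °C → rt
Reagents that add atoms: none
Why: SN2 C-alkylation of the stabilised phosphonate carbanion with the primary allylic bromide gives the α-substituted Still–Gennari reagent; its new stereocentre is lost in step 19.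

Step 19
Reactants: 22 Cγ aldehyde; 29 α-dienylmethyl phosphonate
Product: 30 (Z)-enoate
Conditions: 29, KN(SiMe3)2, 18-crown-6, THF, −78 °C; then 22, −78 °C
Reagents that add atoms: none
Why: Still–Gennari olefination: the bis(trifluoroethyl) phosphonate with a dissociated potassium counter-ion eliminates fast from the kinetic adduct and should give the (Z)-trisubstituted enoate, with the ester cis to the chain from the ring and the dienylmethyl group (Cε) trans to it.

Step 20
Reactants: 30 (Z)-enoate
Product: 31 (Z)-allylic alcohol
Conditions: iBu2AlH, CH2Cl2, −78 °C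
Reagents that add atoms: none
Why: 1,2-Reduction of the conjugated ester to the allylic alcohol by the aluminium hydride; silyl ethers and the skipped triene are untouched.

Step 21
Reactants: 31 (Z)-allylic alcohol
Product: 32 (Z)-allylic acetate
Conditions: Ac2O, pyridine, DMAP (cat.), CH2Cl2, 0 °C
Reagents that add atoms: acetic anhydride, CC(=O)OC(C)=O
Why: Acylation of the only free hydroxyl under nucleophilic catalysis by DMAP.

Step 22
Reactants: 32 (Z)-allylic acetate
Product: 33 seco-dialdehyde
Conditions: (COCl)2, DMSO, CH2Cl2, −78 → −30 °C; then Et3N, −78 → 0 °C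
Reagents that add atoms: none
Why: Swern conditions convert primary triethylsilyl ethers directly into aldehydes (silyl transfer to the chlorosulfonium ion, then the usual collapse of the alkoxysulfonium ylide), while the tertiary triethylsilyl ether, the primary tert-butyldimethylsilyl ether and the acetate should stay.

Step 23
Reactants: 33 seco-dialdehyde
Product: 34 bis-silyl ether of the target
Conditions: Me2AlCl (2.5 equiv), CH2Cl2, −78 °C
Reagents that add atoms: none
Why: The aluminium Lewis acid coordinates the unconjugated aldehyde on the quaternary carbon, the CH end of the trisubstituted alkene three carbons away bonds to the carbonyl carbon and, within the same six-membered array, a hydrogen of the doubly allylic CH2 (trans to the tether in the (Z)-alkene, hence on the side of the vinylic hydrogen) moves to oxygen, leaving the new alkene conjugated with the diene. The closest known reaction type is the Me2AlCl-promoted type-one intramolecular carbonyl-ene cyclisation of unsaturated aldehydes to 2-alkenylcycloalkanols (isopulegol-type closure). The cyclopentane closes in a 5-exo-trig mode onto the carbonyl carbon. The carbinol centre is set by the carbonyl rotamer: the oxygen carrying aluminium should sit on the side of C6, a CH, and not on the side of C2, which is fully substituted and bears the bulky, non-chelating triethylsilyl ether; the ring CH centre follows from the concerted bicyclic transition state, which keeps hydroxyl and alkenyl cis, and allylic strain should turn the diene away from the ring so that the new alkene is (Z). The chemoselectivity needed should come from the substrate: the reacting aldehyde cannot enolise, the conjugated enal is deactivated, sterically buried and has no alkene within reach, the acetoxymethyl hydrogens are electron-poor and cis to the tether, and the remote alkenes could only close large rings. The excess of Me2AlCl takes up the second carbonyl group, and the product leaves as an aluminium alkoxide with loss of methane, which keeps the medium free of protons.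

Step 24
Reactants: 34 bis-silyl ether of the target
Product: 35 target CNP0204268.1
Conditions: HF·pyridine, pyridine, THF, 0 °C → rt
Reagents that add atoms: none
Why: Fluoride-assisted cleavage of both silyl ethers under buffered, mildly acidic conditions that should leave the allylic acetate, the tertiary alcohol and the triene alone and avoid acyl migration.

Compound list

1 | (S)-carvone | CC1=CC[C@@H](CC1=O)C(C)=C | starting material
2 | tert-butyl(3-iodopropoxy)dimethylsilane | ICCCO[Si](C)(C)C(C)(C)C | starting material
3 | (5S,6R)-6-[3-(tert-butyldimethylsilyloxy)propyl]-2-methyl-5-(prop-1-en-2-yl)cyclohex-2-en-1-one (chain trans to isopropenyl) | O=C1[C@H](CCCO[Si](C)(C)C(C)(C)C)[C@@H](C(C)=C)CC=C1C | intermediate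
4 | 2,3-epoxide of 3, oxirane oxygen on the upper face (cis to the C6 chain, trans to isopropenyl) | O=C1[C@H](CCCO[Si](C)(C)C(C)(C)C)[C@@H](C(C)=C)C[C@@H]2O[C@]12C | intermediate
5 | allyl alcohol | C=CCO | starting material
6 | allyl chloromethyl ether (not isolated) | C=CCOCCl | intermediate
7 | (allyloxymethyl)triphenylphosphonium chloride | C=CCOC[P+](c1ccccc1)(c1ccccc1)c1ccccc1.[Cl-] | intermediate
8 | allyl enol ether of 4 (C1=CH–O–allyl, both enol ether geometries) | C=CCOC=C1[C@H](CCCO[Si](C)(C)C(C)(C)C)[C@@H](C(C)=C)C[C@@H]2O[C@]12C | intermediate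
9 | epoxy aldehyde: quaternary C1 with formyl on the upper face and allyl on the lower face, 2,3-epoxide on the upper face | C=CC[C@]1([C@H](CCCO[Si](C)(C)C(C)(C)C)[C@@H](C(C)=C)C[C@@H]2O[C@]12C)C=O | intermediate
10 | diol: C1 hydroxymethyl and C2 tertiary hydroxyl on the upper face, C1 allyl and C2 methyl on the lower face | C=CC[C@]1([C@H](CCCO[Si](C)(C)C(C)(C)C)[C@@H](C(C)=C)CC[C@]1(C)O)CO | intermediate
11 | triol: 10 with the allyl group turned into 3-hydroxypropyl (Cγ–OH) | OCCC[C@]1([C@H](CCCO[Si](C)(C)C(C)(C)C)[C@@H](C(C)=C)CC[C@]1(C)O)CO | intermediate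
12 | Cγ monopivalate of 11 (not isolated) | CC(C)(C)C(=O)OCCC[C@]1([C@H](CCCO[Si](C)(C)C(C)(C)C)[C@@H](C(C)=C)CC[C@]1(C)O)CO | intermediate
13 | Cγ pivalate and C1-CH2 acetate of 11, tertiary hydroxyl free | CC(C)(C)C(=O)OCCC[C@]1([C@H](CCCO[Si](C)(C)C(C)(C)C)[C@@H](C(C)=C)CC[C@]1(C)O)COC(C)=O | intermediate
14 | α-methoxy hydroperoxide from 13, C5–C(CH3)(OCH3)OOH, epimers at that carbon (not isolated) | CC(C)(C)C(=O)OCCC[C@]1([C@H](CCCO[Si](C)(C)C(C)(C)C)[C@@H](C(C)(OC)OO)CC[C@]1(C)O)COC(C)=O | intermediate
15 | C5 alkoxyamine of 2,2,6,6-tetramethylpiperidine, C5 epimers (not isolated) | CC(C)(C)C(=O)OCCC[C@]1([C@H](CCCO[Si](C)(C)C(C)(C)C)C(ON2C(C)(C)CCCC2(C)C)CC[C@]1(C)O)COC(C)=O | intermediate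
16 | C5 ketone | CC(C)(C)C(=O)OCCC[C@]1([C@H](CCCO[Si](C)(C)C(C)(C)C)C(=O)CC[C@]1(C)O)COC(C)=O | intermediate
17 | C5 tertiary allylic alcohol, C5(OH)–C(CH3)=CH2 (either C5 epimer) | CC(C)(C)C(=O)OCCC[C@]1([C@H](CCCO[Si](C)(C)C(C)(C)C)C(O)(C(C)=C)CC[C@]1(C)O)COC(C)=O | intermediate
18 | (E)-C5=C(CH3)CH2OSiMe3 allylic silyl ether, methyl cis to C6 (not isolated) | CC(C)(C)C(=O)OCCC[C@]1([C@H](CCCO[Si](C)(C)C(C)(C)C)/C(=C(\C)CO[Si](C)(C)C)CC[C@]1(C)O)COC(C)=O | intermediate
19 | triol with (E)-C5=C(CH3)CH2OH, C1–CH2OH and C2–OH; Cγ pivalate kept | CC(C)(C)C(=O)OCCC[C@]1([C@H](CCCO[Si](C)(C)C(C)(C)C)/C(=C(\C)CO)CC[C@]1(C)O)CO | intermediate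
20 | tris(triethylsilyl) ether of 19 | CC(C)(C)C(=O)OCCC[C@]1([C@H](CCCO[Si](C)(C)C(C)(C)C)/C(=C(\C)CO[Si](CC)(CC)CC)CC[C@]1(C)O[Si](CC)(CC)CC)CO[Si](CC)(CC)CC | intermediate
21 | Cγ primary alcohol (pivalate of 20 removed) | OCCC[C@]1([C@H](CCCO[Si](C)(C)C(C)(C)C)/C(=C(\C)CO[Si](CC)(CC)CC)CC[C@]1(C)O[Si](CC)(CC)CC)CO[Si](CC)(CC)CC | intermediate
22 | Cγ aldehyde | O=CCC[C@]1([C@H](CCCO[Si](C)(C)C(C)(C)C)/C(=C(\C)CO[Si](CC)(CC)CC)CC[C@]1(C)O[Si](CC)(CC)CC)CO[Si](CC)(CC)CC | intermediate
23 | 6-methylhept-5-en-2-one | CC(=O)CCC=C(C)C | starting material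
24 | 6-methylhepta-1,5-dien-2-yl trifluoromethanesulfonate | C=C(OS(=O)(=O)C(F)(F)F)CCC=C(C)C | intermediate
25 | (E)-3-(tributylstannyl)prop-2-en-1-ol | OC/C=C/[Sn](CCCC)(CCCC)CCCC | starting material
26 | (2E)-8-methyl-4-methylidenenona-2,7-dien-1-ol | OC/C=C/C(=C)CCC=C(C)C | intermediate
27 | (2E)-1-bromo-8-methyl-4-methylidenenona-2,7-diene | BrC/C=C/C(=C)CCC=C(C)C | intermediate
28 | methyl bis(2,2,2-trifluoroethyl)phosphonoacetate | COC(=O)CP(=O)(OCC(F)(F)F)OCC(F)(F)F | starting material
29 | methyl (4E)-2-[bis(2,2,2-trifluoroethoxy)phosphoryl]-10-methyl-6-methylideneundeca-4,9-dienoate (racemic) | COC(=O)C(C/C=C/C(=C)CCC=C(C)C)P(=O)(OCC(F)(F)F)OCC(F)(F)F | intermediate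
30 | (Z)-enoate: Cγ=Cδ(CO2CH3), ester cis to Cβ, Cε carrying the (E)-diene | C=C(CCC=C(C)C)/C=C/C/C(C(=O)OC)=C/CC[C@]1([C@H](CCCO[Si](C)(C)C(C)(C)C)/C(=C(\C)CO[Si](CC)(CC)CC)CC[C@]1(C)O[Si](CC)(CC)CC)CO[Si](CC)(CC)CC | intermediate
31 | (Z)-allylic alcohol (CH2OH on Cδ) | C=C(CCC=C(C)C)/C=C/C/C(CO)=C/CC[C@]1([C@H](CCCO[Si](C)(C)C(C)(C)C)/C(=C(\C)CO[Si](CC)(CC)CC)CC[C@]1(C)O[Si](CC)(CC)CC)CO[Si](CC)(CC)CC | intermediate
32 | (Z)-allylic acetate | C=C(CCC=C(C)C)/C=C/C/C(COC(C)=O)=C/CC[C@]1([C@H](CCCO[Si](C)(C)C(C)(C)C)/C(=C(\C)CO[Si](CC)(CC)CC)CC[C@]1(C)O[Si](CC)(CC)CC)CO[Si](CC)(CC)CC | intermediate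
33 | seco-dialdehyde with skipped-triene arm (precursor of the key step) | C=C(CCC=C(C)C)/C=C/C/C(COC(C)=O)=C/CC[C@]1([C@H](CCCO[Si](C)(C)C(C)(C)C)/C(=C(\C)C=O)CC[C@]1(C)O[Si](CC)(CC)CC)C=O | intermediate
34 | bis-silyl ether of the target (spirocyclic cis-cyclopentanol, conjugated triene) | C=C(/C=C/C=C(\COC(C)=O)[C@@H]1CC[C@]2([C@H](CCCO[Si](C)(C)C(C)(C)C)/C(=C(\C)C=O)CC[C@]2(C)O[Si](CC)(CC)CC)[C@@H]1O)CCC=C(C)C | intermediate
35 | CNP0204268.1 | C=C(/C=C/C=C(\COC(C)=O)[C@@H]1CC[C@]2([C@H](CCCO)/C(=C(\C)C=O)CC[C@]2(C)O)[C@@H]1O)CCC=C(C)C | target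

Total step count: 24. Longest linear sequence: 19 steps from (S)-carvone (steps 1, 2, 4–14 and 19–24).

Steps most likely to fail

1. Step 23 (carbonyl-ene closure). The hydrogen shift may lag behind C–C bond formation, so that the cationic centre next to the acetoxymethyl group is captured or the allylic acetate ionises, and the cis selectivity erodes. Fallback: split the step into a Prins cyclisation and an elimination. From 33, SnCl4 in CH2Cl2 at −78 °C should close the ring with chloride capture at the acetoxymethyl-bearing carbon and give the chloro alcohol F1; DBU in toluene at 60 °C should then remove HCl through the acidic doubly allylic CH2 and return to 34.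

2. Step 11 (1,3-transposition). The geometry of the congested tetrasubstituted alkene may be poorly controlled, and conversion may stall because the equilibrium does not lie far on the product side. Fallback: fix the geometry by the order of two cross-couplings. From 16, CBr4 and PPh3 in toluene at 80 °C should give the dibromoalkene F2; a Stille coupling with Bu3SnCH2OH and Pd(PPh3)4 should replace the less hindered bromine, the one on the C4 side, and give the (Z)-bromo allylic alcohol F3; a Negishi coupling with MeZnCl and Pd(PtBu3)2 should put the methyl group in the place of the remaining bromine with retention and give the allylic alcohol acetate F4; K2CO3 in methanol then removes the acetate and rejoins the route at 19.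

3. Step 5 (Claisen rearrangement). Facial selectivity at C1 may be poor, because the ring conformation of the oxirane-bearing enol ether decides which face the allyl group reaches. Fallback: form the quaternary centre by intermolecular enolate alkylation and place the epoxide afterwards under hydroxyl direction. From 3, a Wittig reaction with the ylide from (methoxymethyl)triphenylphosphonium chloride and KN(SiMe3)2 should give the dienol methyl ether F5; mild hydrolysis (oxalic acid, wet silica) should give the β,γ-unsaturated aldehyde F6; KOtBu and allyl bromide in THF at −78 °C should alkylate the dienolate at C1 anti to the C6 chain and give the α-allyl aldehyde F7; NaBH4 should give the homoallylic alcohol F8; VO(acac)2 and tBuOOH should deliver the epoxide to the upper face under direction by the hydroxymethyl group and give the epoxy alcohol F9; LiEt3BH then opens the epoxide and rejoins the route at 10.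

Further compounds

F1 | step 23 | chloro alcohol: cyclopentanol of 34 with a tertiary chloride on the acetoxymethyl-bearing carbon (epimers at that carbon) | C=C(CCC=C(C)C)/C=C/CC(Cl)(COC(C)=O)[C@@H]1CC[C@]2([C@H](CCCO[Si](C)(C)C(C)(C)C)/C(=C(\C)C=O)CC[C@]2(C)O[Si](CC)(CC)CC)[C@@H]1O
F2 | step 11 | C5 dibromomethylidene compound (dibromoalkene from 16) | CC(C)(C)C(=O)OCCC[C@]1([C@H](CCCO[Si](C)(C)C(C)(C)C)C(=C(Br)Br)CC[C@]1(C)O)COC(C)=O
F3 | step 11 | (Z)-bromo allylic alcohol, bromine cis to C6, CH2OH cis to C4 | CC(C)(C)C(=O)OCCC[C@]1([C@H](CCCO[Si](C)(C)C(C)(C)C)/C(=C(\Br)CO)CC[C@]1(C)O)COC(C)=O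
F4 | step 11 | (E)-allylic alcohol acetate (19 with the C1-CH2 acetate still in place) | CC(C)(C)C(=O)OCCC[C@]1([C@H](CCCO[Si](C)(C)C(C)(C)C)/C(=C(\C)CO)CC[C@]1(C)O)COC(C)=O
F5 | step 5 | dienol methyl ether of 3 (both enol ether geometries) | COC=C1[C@H](CCCO[Si](C)(C)C(C)(C)C)[C@@H](C(C)=C)CC=C1C
F6 | step 5 | β,γ-unsaturated aldehyde (C1 epimers) | O=CC1[C@H](CCCO[Si](C)(C)C(C)(C)C)[C@@H](C(C)=C)CC=C1C
F7 | step 5 | α-allyl aldehyde, formyl on the upper face, allyl on the lower face | C=CC[C@]1([C@H](CCCO[Si](C)(C)C(C)(C)C)[C@@H](C(C)=C)CC=C1C)C=O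
F8 | step 5 | homoallylic alcohol from F7 | C=CC[C@]1([C@H](CCCO[Si](C)(C)C(C)(C)C)[C@@H](C(C)=C)CC=C1C)CO
F9 | step 5 | epoxy alcohol, oxirane oxygen on the upper face | C=CC[C@]1([C@H](CCCO[Si](C)(C)C(C)(C)C)[C@@H](C(C)=C)C[C@@H]2O[C@]12C)CO
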